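**Assumptions (one line each):**
- The lactone 1, acid chloride 7, ylide 3, aldehyde 10, Grignard 11 and 3-bromofuran 36 are taken as commercial.
- Both 2-methylbutanoates are (S), as the target SMILES requires.
- The C4 carbinol epimers from the aldol (step 9) are carried together, because C4 is later oxidised to the ketone.

**Retrosynthesis**
1. Target ⇐ 4α,18-epoxide opened by HCl at C18 ⇐ C4 ketone (sulfonium methylide, axial β attack). The butenolide comes from a 3-furyl ketone (CBS reduction, then ¹O₂). The C12 ketone comes from the C11 acid by Arndt–Eistert/Wolff–Weinreb.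
2. Bold step: rings A and B, the C5 and C9 quaternary centres, C10 and the C9 side-chain carbon C11 are formed together by one intramolecular Diels–Alder of a 2-silyloxy triene. Its only pre-existing stereocentre is C1, from (R)-5-hydroxymethylbutyrolactone. The C8 methyl is corrected afterwards (Saegusa dehydrogenation, then conjugate reduction).
3. The triene comes from a Mukaiyama aldol (C4–C5 bond) of a silyl dienol ether with an aldehyde derived from the lactone.

**Route**

Step 1
Reactants: 1 (R)-5-(hydroxymethyl)dihydrofuran-2(3H)-one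
Product: 2 (R)-5-oxotetrahydrofuran-2-carbaldehyde
Conditions: DMP, NaHCO3, CH2Cl2, 0→25 °C
Reagents that add atoms: none
Why: Dess–Martin oxidation of the primary alcohol; the C1 stereocentre is untouched, and the crude aldehyde is used at once to avoid α-epimerisation.

Step 2
Reactants: 2; 3 tert-butyl 2-(triphenylphosphoranylidene)propanoate
Product: 4 tert-butyl (E)-2-methyl-3-[(R)-5-oxotetrahydrofuran-2-yl]acrylate
Conditions: 3 (1.2 equiv), CH2Cl2, 25 °C
Reagents that add atoms: 3, CC(=P(c1ccccc1)(c1ccccc1)c1ccccc1)C(=O)OC(C)(C)C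
Why: Wittig olefination with a stabilised ylide gives the E-enoate, which fixes the C9=C10 dienophile geometry for the Diels–Alder.

Step 3
Reactants: 4; 5 ethanethiol
Product: 6 tert-butyl (4R,E)-7-(ethylthio)-4-hydroxy-2-methyl-7-oxohept-2-enoate
Conditions: EtSH, AlMe3, CH2Cl2, 0 °C
Reagents that add atoms: 5, CCS
Why: Me2AlSEt opens the lactone (Weinreb-type aluminium thiolysis) to the thioester and free C1–OH; the hindered tert-butyl enoate is spared and C1 keeps its (R) configuration.

Step 4
Reactants: 6; 7 (S)-2-methylbutanoyl chloride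
Product: 8 tert-butyl (4R,E)-7-(ethylthio)-2-methyl-4-{[(S)-2-methylbutanoyl]oxy}-7-oxohept-2-enoate
Conditions: 7, Et3N, DMAP, CH2Cl2, 0→25 °C
Reagents that add atoms: 7, CC[C@H](C)C(=O)Cl
Why: O-acylation installs the final C1 ester early, so no hindered late-stage acylation is needed; no stereocentre changes.

Step 5
Reactants: 8
Product: 9 tert-butyl (4R,E)-2-methyl-4-{[(S)-2-methylbutanoyl]oxy}-7-oxohept-2-enoate
Conditions: Et3SiH, 10% Pd/C, acetone, 25 °C
Reagents that add atoms: none
Why: Fukuyama reduction converts the thioester to the aldehyde (C4) chemoselectively, leaving the esters and enoate intact.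

Step 6
Reactants: 10 3-(benzyloxy)propanal; 11 (E)-1-propenylmagnesium bromide
Product: 12 (E)-1-(benzyloxy)hex-4-en-3-ol
Conditions: 11, THF, −78→0 °C
Reagents that add atoms: 11, C/C=C/[Mg]Br
Why: 1,2-Grignard addition builds the C6–C7=C8–C17 unit (racemic carbinol, destroyed in the next step).

Step 7
Reactants: 12
Product: 13 (E)-1-(benzyloxy)hex-4-en-3-one
Conditions: MnO2, CH2Cl2, 25 °C
Reagents that add atoms: none
Why: MnO2 oxidises the allylic alcohol to the enone, with no stereochemical consequence.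

Step 8
Reactants: 13; 14 TBSOTf
Product: 15 silyl dienol ether C/C=C/C(OTBS)=CCOBn
Conditions: 14, Et3N, CH2Cl2, 0 °C (used crude)
Reagents that add atoms: 14, CC(C)(C)[Si](C)(C)OS(=O)(=O)C(F)(F)F
Why: Soft α′-enolisation gives the 2-silyloxydiene whose C5 terminus is nucleophilic.

Step 9
Reactants: 15; 9
Product: 16 β-hydroxy ketone (C4/C5 epimeric mixture)
Conditions: BF3·OEt2, CH2Cl2, −78 °C
Reagents that add atoms: none
Why: Mukaiyama aldol of the dienol ether at C5 onto aldehyde 9 forms the C4–C5 bond; the TBS group is lost on work-up, and C5 is epimerisable and destroyed on enolisation, so only C4 is carried.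

Step 10
Reactants: 16; 17 TESOTf
Product: 18 C4-OTES ketone
Conditions: 17, 2,6-lutidine, CH2Cl2, −78→0 °C
Reagents that add atoms: 17, CC[Si](CC)(CC)OS(=O)(=O)C(F)(F)F
Why: Silyl protection prevents retro-aldol and E1cB loss of the C4 oxygen.

Step 11
Reactants: 18; 14 TBSOTf
Product: 19 trans-decalin (IMDA adduct: C5 CH2OBn, C6 OTBS enol ether, C8-epi Me, C9 Me/CO2tBu)
Conditions: (i) 14, Et3N, CH2Cl2, 0 °C, then solvent swap; (ii) PhMe, BHT, 140 °C, sealed tube
Reagents that add atoms: 14, CC(C)(C)[Si](C)(C)OS(=O)(=O)C(F)(F)F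
Why: Proposed new method: enolisation gives the tetrasubstituted 2-silyloxydiene C5=C6–C7=C8, which adds to the E-tiglate C10=C9 through the four-atom C1–C4 tether in a chair-like endo TS with both tether oxygens pseudo-equatorial, forming rings A and B at once; the (R)-C1 ester sets the tether face and the tether-outside diene with E-dienophile gives trans-fusion, so C5 (C19 α, axial), C10 (H β) and C9 (C20 α, C11 β) arise together and C8 is formed epimeric; closest known reaction is the Type-1 IMDA of 1,7,9-decatrienes with 2-siloxydienes (Roush/Deslongchamps-type).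

Step 12
Reactants: 19
Product: 20 enone (C6=O, C7=C8)
Conditions: Pd(OAc)2 (1.1 equiv), MeCN, 25 °C
Reagents that add atoms: none
Why: Saegusa–Ito oxidation of the silyl enol ether gives the enone and erases the C8 stereocentre.

Step 13
Reactants: 20
Product: 21 C6 ketone with C8 Me α / H β
Conditions: [(Ph3P)CuH]6, PhMe, −20→0 °C
Reagents that add atoms: none
Why: Proposed new method: CuH conjugate reduction of the β,β-disubstituted enone, with hydride delivered axially from the β face (the α face is blocked by axial C20 and C19), gives H8 β and the equatorial α methyl; closest known reaction is Stryker conjugate reduction of 3-substituted cyclohexenones.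

Step 14
Reactants: 21
Product: 22 6α-alcohol
Conditions: NaBH4, EtOH, 25 °C
Reagents that add atoms: none
Why: A small hydride attacks axially from the β face (the α side is shielded by axial C19), giving the equatorial 6α-OH.

Step 15
Reactants: 22; 23 acetic anhydride
Product: 24 C6-acetate
Conditions: 23, py, DMAP, CH2Cl2, 40 °C
Reagents that add atoms: 23, CC(=O)OC(C)=O
Why: Acetylation installs the final C6 acetate and protects the alcohol before the C4 oxidation.

Step 16
Reactants: 24
Product: 25 C4 alcohol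
Conditions: PPTS, MeOH, 40 °C
Reagents that add atoms: none
Why: Mild acid selectively cleaves the TES ether.

Step 17
Reactants: 25
Product: 26 C4 ketone
Conditions: DMP, NaHCO3, CH2Cl2, 25 °C
Reagents that add atoms: none
Why: Oxidation removes the C4 stereocentre and gives the ketone needed for methylenation.

Step 18
Reactants: 26
Product: 27 carboxylic acid (C11)
Conditions: TFA, CH2Cl2 (1:4), 0→25 °C
Reagents that add atoms: none
Why: The tert-butyl ester is cleaved by acidolysis while the epoxide is not yet present.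

Step 19
Reactants: 27
Product: 28 C19 primary alcohol
Conditions: H2 (1 atm), 10% Pd/C, EtOAc, 25 °C
Reagents that add atoms: none
Why: Hydrogenolysis of the benzyl ether (no alkenes are present yet).

Step 20
Reactants: 28; 23
Product: 29 C19-acetate acid
Conditions: 23, py, DMAP, CH2Cl2, 25 °C; then aq. NaHCO3
Reagents that add atoms: 23, CC(=O)OC(C)=O
Why: Acetylation installs the final C19 acetate, and the aqueous work-up returns the acid from its mixed anhydride.

Step 21
Reactants: 29; 30 diazomethane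
Product: 31 α-diazoketone
Conditions: (COCl)2, DMF (cat.), CH2Cl2, 0 °C; then 30, Et2O, 0 °C
Reagents that add atoms: 30, C=[N+]=[N-]
Why: The acid chloride (not isolated) is converted to the diazoketone, the first stage of the Arndt–Eistert homologation.

Step 22
Reactants: 31; 32 N,O-dimethylhydroxylamine
Product: 33 Weinreb amide (C11H2–C12)
Conditions: AgOBz (20 mol%), Et3N, MeNH(OMe)·HCl, THF, 25 °C
Reagents that add atoms: 32, CONC
Why: Ag-catalysed Wolff rearrangement inserts C11 between C9 and the former acid carbon (now C12), with retention at the migrating quaternary C9, and the ketene is trapped as the Weinreb amide.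

Step 23
Reactants: 33; 34 trimethylsulfonium iodide
Product: 35 4α,18-epoxide
Conditions: 34, n-BuLi, THF, −10→0 °C
Reagents that add atoms: 34, C[S+](C)C.[I-]
Why: Corey–Chaykovsky methylenation with a sulfonium ylide attacks the C4 ketone axially from the β face (the equatorial α trajectory is blocked by axial C19), giving C18 β and O α.

Step 24
Reactants: 35; 36 3-bromofuran
Product: 37 3-furyl ketone (C12=O)
Conditions: 36, n-BuLi, THF, −78 °C; then 35, −78→−20 °C
Reagents that add atoms: 36, Brc1ccoc1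
Why: 3-Furyllithium adds once to the chelated Weinreb amide, so no over-addition occurs.

Step 25
Reactants: 37
Product: 38 (12S)-alcohol
Conditions: (R)-Me-CBS (20 mol%), BH3·SMe2, THF, −20 °C
Reagents that add atoms: none
Why: Corey–Bakshi–Shibata reduction sets C12 (S), by analogy with the acetophenone (aryl > alkyl) model in which (S)-CBS gives the (R)-alcohol.

Step 26
Reactants: 38; 7
Product: 39 C12-[(S)-2-methylbutanoate]
Conditions: 7, py, DMAP, CH2Cl2, 40 °C
Reagents that add atoms: 7, CC[C@H](C)C(=O)Cl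
Why: Esterification of the hindered secondary alcohol with retention at C12.

Step 27
Reactants: 39; 40 singlet oxygen
Product: 41 4-substituted 5-hydroxybutenolide
Conditions: O2, visible light, Rose Bengal, iPr2NEt, CH2Cl2, −78 °C
Reagents that add atoms: 40, O=O
Why: [4+2] of ¹O₂ across the furan, then base-induced Kornblum–DeLaMare opening at the less hindered bridgehead, gives the γ-hydroxybutenolide with the carbonyl remote from C13.

Step 28
Reactants: 41
Product: 42 butenolide-epoxide
Conditions: NaBH4, EtOH, −78→0 °C; then AcOH/NaOAc buffer, pH 5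
Reagents that add atoms: none
Why: The ring-opened aldehyde-carboxylate is reduced and the cis-γ-hydroxy enoic acid relactonises, replacing C16–OH by H; no stereocentre is involved.

Step 29
Reactants: 42; 43 hydrogen chloride
Product: 44 ajugaciliatin A
Conditions: HCl (1 M in Et2O), CH2Cl2, −20 °C
Reagents that add atoms: 43, Cl
Why: Chloride opens the spiro-epoxide by SN2 at the primary C18, because the tertiary, neopentyl C4 is hindered, so C4 is retained as the tertiary 4α-OH.

**Compound list**

1 | (R)-5-(hydroxymethyl)dihydrofuran-2(3H)-one | OC[C@H]1CCC(=O)O1 | starting material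
2 | (R)-5-oxotetrahydrofuran-2-carbaldehyde | O=C[C@H]1CCC(=O)O1 | intermediate
3 | tert-butyl 2-(triphenylphosphoranylidene)propanoate | CC(=P(c1ccccc1)(c1ccccc1)c1ccccc1)C(=O)OC(C)(C)C | starting material
4 | tert-butyl (E)-2-methyl-3-[(R)-5-oxotetrahydrofuran-2-yl]acrylate | CC(C)(C)OC(=O)/C(C)=C/[C@H]1CCC(=O)O1 | intermediate
5 | ethanethiol | CCS | starting material
6 | tert-butyl (4R,E)-7-(ethylthio)-4-hydroxy-2-methyl-7-oxohept-2-enoate | CCSC(=O)CC[C@@H](O)/C=C(\C)C(=O)OC(C)(C)C | intermediate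
7 | (S)-2-methylbutanoyl chloride | CC[C@H](C)C(=O)Cl | starting material
8 | thioester C1-(S)-2-methylbutanoate | CCSC(=O)CC[C@@H](OC(=O)[C@@H](C)CC)/C=C(\C)C(=O)OC(C)(C)C | intermediate
9 | tert-butyl (4R,E)-2-methyl-4-{[(S)-2-methylbutanoyl]oxy}-7-oxohept-2-enoate | O=CCC[C@@H](OC(=O)[C@@H](C)CC)/C=C(\C)C(=O)OC(C)(C)C | intermediate
10 | 3-(benzyloxy)propanal | O=CCCOCc1ccccc1 | starting material
11 | (E)-1-propenylmagnesium bromide | C/C=C/[Mg]Br | starting material
12 | (E)-1-(benzyloxy)hex-4-en-3-ol | C/C=C/C(O)CCOCc1ccccc1 | intermediate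
13 | (E)-1-(benzyloxy)hex-4-en-3-one | C/C=C/C(=O)CCOCc1ccccc1 | intermediate
14 | tert-butyldimethylsilyl triflate | CC(C)(C)[Si](C)(C)OS(=O)(=O)C(F)(F)F | starting material
15 | TBS silyl dienol ether of 13 | C/C=C/C(O[Si](C)(C)C(C)(C)C)=CCOCc1ccccc1 | intermediate
16 | aldol adduct (C4/C5 epimeric mixture) | C/C=C/C(=O)C(COCc1ccccc1)C(O)CC[C@@H](OC(=O)[C@@H](C)CC)/C=C(\C)C(=O)OC(C)(C)C | intermediate
17 | triethylsilyl triflate | CC[Si](CC)(CC)OS(=O)(=O)C(F)(F)F | starting material
18 | C4-OTES ketone | C/C=C/C(=O)C(COCc1ccccc1)C(O[Si](CC)(CC)CC)CC[C@@H](OC(=O)[C@@H](C)CC)/C=C(\C)C(=O)OC(C)(C)C | intermediate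
19 | IMDA adduct (Δ6 TBS enol ether, 8-epi) | CC(C)(C)OC(=O)[C@@]1(C)[C@@H](C)C=C(O[Si](C)(C)C(C)(C)C)[C@]2(COCc3ccccc3)[C@@H]1[C@H](OC(=O)[C@@H](C)CC)CC[C@H]2O[Si](CC)(CC)CC | intermediate
20 | Δ7-6-ketone | CC(C)(C)OC(=O)[C@@]1(C)C(C)=CC(=O)[C@]2(COCc3ccccc3)[C@@H]1[C@H](OC(=O)[C@@H](C)CC)CC[C@H]2O[Si](CC)(CC)CC | intermediate
21 | C6 ketone, C8 corrected | CC(C)(C)OC(=O)[C@@]1(C)[C@H](C)CC(=O)[C@]2(COCc3ccccc3)[C@@H]1[C@H](OC(=O)[C@@H](C)CC)CC[C@H]2O[Si](CC)(CC)CC | intermediate
22 | 6α-alcohol | CC(C)(C)OC(=O)[C@@]1(C)[C@H](C)C[C@H](O)[C@]2(COCc3ccccc3)[C@@H]1[C@H](OC(=O)[C@@H](C)CC)CC[C@H]2O[Si](CC)(CC)CC | intermediate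
23 | acetic anhydride | CC(=O)OC(C)=O | starting material
24 | 6α-acetate | CC(C)(C)OC(=O)[C@@]1(C)[C@H](C)C[C@H](OC(C)=O)[C@]2(COCc3ccccc3)[C@@H]1[C@H](OC(=O)[C@@H](C)CC)CC[C@H]2O[Si](CC)(CC)CC | intermediate
25 | C4 alcohol | CC(C)(C)OC(=O)[C@@]1(C)[C@H](C)C[C@H](OC(C)=O)[C@]2(COCc3ccccc3)[C@@H]1[C@H](OC(=O)[C@@H](C)CC)CC[C@H]2O | intermediate
26 | C4 ketone | CC(C)(C)OC(=O)[C@@]1(C)[C@H](C)C[C@H](OC(C)=O)[C@]2(COCc3ccccc3)[C@@H]1[C@H](OC(=O)[C@@H](C)CC)CCC2=O | intermediate
27 | C11 acid | OC(=O)[C@@]1(C)[C@H](C)C[C@H](OC(C)=O)[C@]2(COCc3ccccc3)[C@@H]1[C@H](OC(=O)[C@@H](C)CC)CCC2=O | intermediate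
28 | C19 alcohol acid | OC(=O)[C@@]1(C)[C@H](C)C[C@H](OC(C)=O)[C@]2(CO)[C@@H]1[C@H](OC(=O)[C@@H](C)CC)CCC2=O | intermediate
29 | C19-acetate acid | OC(=O)[C@@]1(C)[C@H](C)C[C@H](OC(C)=O)[C@]2(COC(C)=O)[C@@H]1[C@H](OC(=O)[C@@H](C)CC)CCC2=O | intermediate
30 | diazomethane | C=[N+]=[N-] | starting material
31 | diazoketone | [N-]=[N+]=CC(=O)[C@@]1(C)[C@H](C)C[C@H](OC(C)=O)[C@]2(COC(C)=O)[C@@H]1[C@H](OC(=O)[C@@H](C)CC)CCC2=O | intermediate
32 | N,O-dimethylhydroxylamine | CONC | starting material
33 | Weinreb amide | CON(C)C(=O)C[C@@]1(C)[C@H](C)C[C@H](OC(C)=O)[C@]2(COC(C)=O)[C@@H]1[C@H](OC(=O)[C@@H](C)CC)CCC2=O | intermediate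
34 | trimethylsulfonium iodide | C[S+](C)C.[I-] | starting material
35 | 4α,18-epoxide Weinreb amide | CON(C)C(=O)C[C@@]1(C)[C@H](C)C[C@H](OC(C)=O)[C@]2(COC(C)=O)[C@@H]1[C@H](OC(=O)[C@@H](C)CC)CC[C@]2(O3)C3 | intermediate
36 | 3-bromofuran | Brc1ccoc1 | starting material
37 | 3-furyl ketone | O=C(C[C@@]1(C)[C@H](C)C[C@H](OC(C)=O)[C@]2(COC(C)=O)[C@@H]1[C@H](OC(=O)[C@@H](C)CC)CC[C@]2(O3)C3)c1ccoc1 | intermediate
38 | (12S)-alcohol | O[C@@H](C[C@@]1(C)[C@H](C)C[C@H](OC(C)=O)[C@]2(COC(C)=O)[C@@H]1[C@H](OC(=O)[C@@H](C)CC)CC[C@]2(O3)C3)c1ccoc1 | intermediate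
39 | C12 ester (furan) | CC[C@H](C)C(=O)O[C@@H](C[C@@]1(C)[C@H](C)C[C@H](OC(C)=O)[C@]2(COC(C)=O)[C@@H]1[C@H](OC(=O)[C@@H](C)CC)CC[C@]2(O3)C3)c1ccoc1 | intermediate
40 | singlet oxygen (from O2) | O=O | starting material
41 | 5-hydroxybutenolide | CC[C@H](C)C(=O)O[C@@H](C[C@@]1(C)[C@H](C)C[C@H](OC(C)=O)[C@]2(COC(C)=O)[C@@H]1[C@H](OC(=O)[C@@H](C)CC)CC[C@]2(O3)C3)C1=CC(=O)OC1O | intermediate
42 | butenolide epoxide | CC[C@H](C)C(=O)O[C@@H](C[C@@]1(C)[C@H](C)C[C@H](OC(C)=O)[C@]2(COC(C)=O)[C@@H]1[C@H](OC(=O)[C@@H](C)CC)CC[C@]2(O3)C3)C1=CC(=O)OC1 | intermediate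
43 | hydrogen chloride | Cl | starting material
44 | ajugaciliatin A | CC[C@H](C)C(=O)O[C@@H](C[C@@]1(C)[C@H](C)C[C@H](OC(C)=O)[C@]2(COC(C)=O)[C@@H]1[C@H](OC(=O)[C@@H](C)CC)CC[C@]2(O)CCl)C1=CC(=O)OC1 | target

**Totals:** 29 steps; longest linear sequence 26 steps (1→9 in steps 1–5, then steps 9–29). Steps 6–8 are a parallel branch.

**Three steps most likely to fail**
1. **Step 11 (IMDA).** The diene terminus and dienophile are both fully substituted, and the endo/chair preference and silyl enol ether geometry are uncertain.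
   - Fallback: replace the one-step annulation with a Robinson/Hajos–Parrish-type route. Annulate a 2-(benzyloxymethyl)cyclohexane-1,3-dione with ethyl vinyl ketone, then set trans-fusion and C9 by Stork reductive alkylation and a Johnson–Claisen on a C1 allylic alcohol.
2. **Steps 12–13 (Saegusa, then CuH reduction to fix C8).** Hydride delivery to C8, flanked by the quaternary C9, may be slow or unselective.
   - Fallback: swap the benzyl ether for a silyl ether in the aldol partner and do a Li/NH3 (Stork) enone reduction. Axial protonation of the β-carbanion gives H8 axial, so the equatorial Me is set thermodynamically.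
3. **Step 29 (HCl opening).** Opening at tertiary C4, or rearrangement, would compete with SN2 at C18.
   - Fallback: skip the epoxide. Methylenate the C4 ketone (Ph3P=CH2) and carry the 4(18)-alkene to the end, then install the chlorohydrin by NCS/H2O chlorohydroxylation, which puts Cl on C18 and OH on C4 Markovnikov.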